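**Retrosynthetic overview**
- Ring A (ε-lactone) is closed last: C1–C2 by an intramolecular Reformatsky reaction of a C4–O bromoacetate on a C1 aldehyde; the second C4 methyl group comes from MeLi addition to a C5 acetyl group. Ring E (furanone) comes from C16 acylation and hydroxylation of the spiro γ-lactone D.
- Key disconnection: ring B is cut at C6–C7 and C5–C10, a radical [4+2] annulation of methyl vinyl ketone (C4, C5, C6) onto a ring C/D precursor that carries a neopentyl iodide (C7 on C8) and a ketene dithioacetal (C10=C1 on C9).
- Enabling feature: ring B lies between the quaternary carbons C8 and C10, C6 and C7 are plain CH2 groups, C5 carries C4 (a carbonyl at this stage) and C10 carries the oxygenated C1. C5–C6 therefore maps onto the α,β-carbons of an enone, and C10=C1 onto an electron-rich tetrasubstituted ketene dithioacetal that the C5 radical, held on C8, can reach on one face only.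
- Ring D comes from acid-catalysed lactonisation of a C14 dienyl propanoic acid (dienyl triflate + zinc homoenolate); ring C, C9 and the C13 methyl group come from (S)-carvone, the quaternary C8 from two enolate alkylations.
- Order of ring formation: C (chiral pool) → D → B (key step) → E → A.

Key step: step 10

Remark: atom numbers in names follow terpenoid numbering of the target — C1–C5 and C10 in ring A (ring oxygen between C3 and C4), C5–C10 in ring B, C8, C9, C11–C14 in ring C, C14–C16 and C20 in ring D, C16–C19 in ring E; α is the face of the C9 hydrogen, β that of the C8 and C10 methyl groups; the target is then (1S,5R,8R,9R,10R,14S,16R).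

**Route**

Step 1
Reactants: 1 (S)-(+)-carvone
Product: 2 trans-6-methylcarvone
Conditions: LiN(iPr)2, THF, −78 °C; MeI, −78 → 0 °C
Reagents that add atoms: iodomethane, CI
Why: Kinetic deprotonation of the enone at the α′ carbon (C8) and enolate alkylation with iodomethane is standard for carvone; the methyl group enters anti to the isopropenyl group, but this centre is planarised again in step 2.

Step 2
Reactants: 2 trans-6-methylcarvone
Product: 3 hydroxymethyl ketone
Conditions: LiN(iPr)2, THF, −78 °C; CH2O (gas, from cracked paraformaldehyde), −78 °C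
Reagents that add atoms: formaldehyde, C=O
Why: The tetrasubstituted lithium enolate undergoes an aldol addition to monomeric formaldehyde on the face anti to the neighbouring isopropenyl group, which sets the quaternary C8 with the CH2OH group (C7) α and the methyl group β, cis to C10.

Step 3
Reactants: 3 hydroxymethyl ketone
Product: 4 neopentyl iodide
Conditions: PPh3, I2, imidazole, toluene, 90 °C
Reagents that add atoms: iodine, II
Why: Appel-type iodination converts the neopentyl primary alcohol into the iodide by SN2 displacement of the oxyphosphonium group, a slow but known substitution at elevated temperature that touches no stereocentre.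

Step 4
Reactants: 4 neopentyl iodide
Product: 5 methyl ketone
Conditions: OsO4 (2 mol%), NaIO4, 2,6-lutidine, dioxane–H2O (3:1), rt
Reagents that add atoms: sodium periodate, [Na+].[O-]I(=O)(=O)=O
Why: Lemieux–Johnson oxidation (dihydroxylation by catalytic OsO4, glycol cleavage by NaIO4) cleaves the electron-rich 1,1-disubstituted isopropenyl alkene, while the electron-poor trisubstituted enone alkene should react much more slowly; no stereocentre is formed.

Step 5
Reactants: 5 methyl ketone
Product: 6 dioxolane
Conditions: (Me3SiOCH2)2, Me3SiOTf (5 mol%), CH2Cl2, −78 → −20 °C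
Reagents that add atoms: 1,2-bis(trimethylsilyloxy)ethane, C[Si](C)(C)OCCO[Si](C)(C)C
Why: Silyl triflate-catalysed ketalisation protects the saturated methyl ketone chemoselectively, since the conjugated, α-quaternary enone carbonyl is far less electrophilic; no stereocentre is formed.

Step 6
Reactants: 6 dioxolane
Product: 7 dienyl triflate
Conditions: KN(SiMe3)2, THF, −78 °C; PhNTf2, −78 → 0 °C
Reagents that add atoms: N-phenylbis(trifluoromethanesulfonimide), O=S(=O)(N(c1ccccc1)S(=O)(=O)C(F)(F)F)C(F)(F)F
Why: With no α′ hydrogen left, the base removes a γ-hydrogen (C11) to give the extended dienolate, whose O-sulfonylation gives the 1,3-dienyl triflate (enol triflate formation); no stereocentre is formed.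

Step 7
Reactants: 7 dienyl triflate; 8 (3-ethoxy-3-oxopropyl)zinc bromide
Product: 9 diene ester
Conditions: Pd(PPh3)4 (5 mol%), THF, 60 °C
Reagents that add atoms: none
Why: Negishi coupling of the hindered dienyl triflate with the ester-stabilised zinc homoenolate under catalysis by zerovalent palladium forms the C14–C15 bond, and the neopentyl iodide, which has no β-hydrogen and adds only slowly to zerovalent palladium, should survive; no stereocentre is formed.

Step 8
Reactants: 9 diene ester
Product: 12 spiro lactone ketone, via dienyl acid 10 (not isolated), via dioxolane lactone 11 (not isolated)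
Conditions: LiOH, THF–H2O, rt; 1 M HCl, extraction; CF3SO3H (10 mol%), CH2Cl2, 0 °C; then acetone–H2O, rt
Reagents that add atoms: lithium hydroxide, [Li+].[OH-]; water, O
Why: After ester hydrolysis, Brønsted acid-catalysed hydro-lactonisation of the dienoic acid (protonation at C11, 5-exo capture of the tertiary allylic cation at C14 by the carboxyl group) should give the spiro γ-lactone with the C12=C13 alkene in place, the oxygen adding to the α-face anti to the axial C8 methyl group, which is also the more stable arrangement (C–O axial, C15 equatorial); aqueous acetone then hydrolyses the dioxolane.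

Step 9
Reactants: 12 spiro lactone ketone; 13 2-(trimethylsilyl)-1,3-dithiane
Product: 14 ketene dithioacetal
Conditions: 13, n-BuLi, THF, −78 → −20 °C; then 12, −78 → 0 °C
Reagents that add atoms: none
Why: Peterson olefination: the small, highly nucleophilic silyl-stabilised dithianyl anion should add to the methyl ketone faster than it enolises it or attacks the lactone, and loss of lithium trimethylsilanolate gives the tetrasubstituted ketene dithioacetal; no stereocentre is formed.

Step 10
Reactants: 14 ketene dithioacetal; 15 but-3-en-2-one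
Product: 16 B/C/D tricycle
Conditions: 15 (3 equiv), Bu3SnH (1.3 equiv) + AIBN (0.2 equiv) added over 8 h, benzene (0.01 M), 80 °C
Reagents that add atoms: none
Why: Proposed new method: Bu3Sn• abstracts iodine from the neopentyl C7–I bond, the nucleophilic primary C7 radical adds to the CH2 terminus of enone 15 (Giese addition, forming C6–C7), and the resulting electrophilic α-keto radical at C5 closes ring B by 6-exo-trig attack on C10 of the electron-rich ketene dithioacetal (forming C5–C10), after which the bis-thio-stabilised C1 radical takes hydrogen from Bu3SnH. The closest known reaction types are the tin hydride-mediated Giese addition of alkyl iodides to enones and the 6-exo cyclisation of α-carbonyl radicals onto electron-rich alkenes; their coupling into a radical [4+2] annulation that creates a quaternary carbon has not been shown on this substrate class. The polarity alternation (nucleophilic radical on electron-poor alkene, then electrophilic radical on electron-rich alkene) secures the chemoselectivity, and the two sulfur atoms on C1 direct the second attack to C10 and not to C1. C10 is controlled by the ring C stereocentres: A(1,3) strain holds the C9–H bond in the plane of the tetrasubstituted C10=C1 bond, and the C5 radical, tethered through C7 on the α-side of C8, can only reach the face that puts the C10 methyl group axial (β, syn to the C8 methyl group) and C1 equatorial. C5 is set by the chair-like transition state with the acetyl group equatorial (C5–H α), and since C5 is α to the ketone it can be equilibrated to this trans arrangement. The step needs a low, steady Bu3SnH concentration so that neither the C7 radical nor the C5 radical is reduced before C–C bond formation, which the slow addition secures.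

Step 11
Reactants: 16 B/C/D tricycle
Product: 18 silyl ether, via tertiary alcohol 17 (not isolated)
Conditions: MeLi, CeCl3, THF, −78 °C; aqueous work-up; Me3SiOTf, 2,6-lutidine, CH2Cl2, −78 °C
Reagents that add atoms: methyllithium, [Li]C; trimethylsilyl trifluoromethanesulfonate, C[Si](C)(C)OS(=O)(=O)C(F)(F)F
Why: MeCeCl2 adds to the hindered, enolisable methyl ketone without enolisation and much faster than to the γ-lactone (1,2-addition), and silylation of the crude tertiary alcohol protects it for the enolate chemistry that follows; C4 carries two methyl groups and is no stereocentre.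

Step 12
Reactants: 19 methyl 2-methyl-3-oxobutanoate
Product: 20 methyl (E)-3-methoxy-2-methylbut-2-enoate
Conditions: HC(OMe)3, H2SO4 (cat.), MeOH, rt
Reagents that add atoms: trimethyl orthoformate, COC(OC)OC
Why: Acid-catalysed reaction of the β-keto ester with the orthoformate gives the β-methoxy enoate (enol ether formation via the dimethyl ketal), as is known for acetoacetates; the E isomer is expected and the alkene geometry is lost later.

Step 13
Reactants: 20 methyl (E)-3-methoxy-2-methylbut-2-enoate
Product: 21 (E)-3-methoxy-2-methylbut-2-enoic acid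
Conditions: NaOH, MeOH–H2O, 60 °C; then HCl to pH 3, 0 °C
Reagents that add atoms: sodium hydroxide, [Na+].[OH-]
Why: Saponification of the ester and careful cold acidification should give the acid, the enol ether being stable to base.

Step 14
Reactants: 21 (E)-3-methoxy-2-methylbut-2-enoic acid
Product: 22 (E)-3-methoxy-2-methylbut-2-enoyl chloride
Conditions: (COCl)2, DMF (cat.), CH2Cl2, 0 °C → rt
Reagents that add atoms: oxalyl chloride, ClC(=O)C(Cl)=O
Why: Oxalyl chloride with catalytic DMF converts the acid into the acid chloride (Vilsmeier-type activation), as is known for 3-alkoxyacryloyl chlorides.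

Step 15
Reactants: 18 silyl ether; 22 (E)-3-methoxy-2-methylbut-2-enoyl chloride
Product: 23 β-keto lactone
Conditions: LiN(SiMe3)2 (2.2 equiv), THF, −78 °C; then 22, −78 °C
Reagents that add atoms: none
Why: Crossed Claisen-type C-acylation of the lactone lithium enolate at C16 by the acid chloride gives the β-keto lactone, the second equivalent of base taking up the more acidic product; C16 remains epimerisable at this stage.

Step 16
Reactants: 23 β-keto lactone
Product: 25 furanone alcohol, via hydroxy keto lactone 24 (not isolated)
Conditions: KN(SiMe3)2, THF, −78 °C; 2-(phenylsulfonyl)-3-phenyloxaziridine, −78 °C; work-up; PPTS, MeOH, 40 °C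
Reagents that add atoms: 2-(phenylsulfonyl)-3-phenyloxaziridine, O=S(=O)(N1OC1c1ccccc1)c1ccccc1
Why: Electrophilic enolate hydroxylation by the N-sulfonyloxaziridine should occur on the face of ring D syn to the planar C13 and anti to the quaternary C8, which sets C16; mild acid then closes ring E by addition–elimination of the tertiary hydroxyl group on the β-methoxy enone (loss of methanol, 3(2H)-furanone formation) and removes the silyl ether.

Step 17
Reactants: 25 furanone alcohol
Product: 26 bromoacetate
Conditions: BrCH2COBr, pyridine, CH2Cl2, 0 °C → rt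
Reagents that add atoms: bromoacetyl bromide, BrCC(Br)=O
Why: O-acylation of the hindered tertiary alcohol with the highly reactive acid bromide (via the acylpyridinium ion or bromoketene) should give the bromoacetate; no stereocentre is formed.

Step 18
Reactants: 26 bromoacetate
Product: 27 aldehyde
Conditions: PhI(OCOCF3)2, MeCN–H2O (9:1), 0 °C
Reagents that add atoms: water, O
Why: Oxidative dithioacetal cleavage with the hypervalent iodine reagent unmasks the neopentyl aldehyde under conditions that should leave the bromoacetate, the alkene and the furanone untouched; the aldehyde has no α-hydrogen and cannot epimerise.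

Step 19
Reactants: 27 aldehyde
Product: 28 hydroxy lactone
Conditions: SmI2 (2.5 equiv), THF, −78 °C
Reagents that add atoms: none
Why: Intramolecular Reformatsky reaction: SmI2 reduces the α-bromo ester to the trivalent samarium enolate, which adds to the C1 aldehyde to close the seven-membered lactone, and with the enolate forced to attack anti to C9, Felkin–Anh-type induction by the quaternary C10 (carbonyl oxygen on the side of C5, hydrogen on the side of the C10 methyl group) should give the 1α (S) alcohol.

Step 20
Reactants: 28 hydroxy lactone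
Product: 29 target compound CNP0131208.2
Conditions: Ac2O, pyridine, DMAP (cat.), CH2Cl2, 0 °C
Reagents that add atoms: acetic anhydride, CC(=O)OC(C)=O
Why: Acetylation of the secondary alcohol (esterification with retention at C1) gives the target, and a short reaction time at 0 °C should avoid β-elimination of the acetate.

**Compound list**

1 | (S)-(+)-carvone, (5S)-2-methyl-5-(prop-1-en-2-yl)cyclohex-2-en-1-one | CC(=C)[C@H]1CC=C(C)C(=O)C1 | starting material
2 | trans-6-methylcarvone, (5S,6R)-2,6-dimethyl-5-(prop-1-en-2-yl)cyclohex-2-en-1-one | C[C@@H]1[C@H](CC=C(C)C1=O)C(C)=C | intermediate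
3 | hydroxymethyl ketone, (5R,6S)-6-(hydroxymethyl)-2,6-dimethyl-5-(prop-1-en-2-yl)cyclohex-2-en-1-one (CH2OH trans to isopropenyl) | OC[C@]1(C)[C@H](CC=C(C)C1=O)C(C)=C | intermediate
4 | neopentyl iodide, (5R,6R)-6-(iodomethyl)-2,6-dimethyl-5-(prop-1-en-2-yl)cyclohex-2-en-1-one | IC[C@]1(C)[C@H](CC=C(C)C1=O)C(C)=C | intermediate
5 | methyl ketone, (5S,6R)-5-acetyl-6-(iodomethyl)-2,6-dimethylcyclohex-2-en-1-one | IC[C@]1(C)[C@H](CC=C(C)C1=O)C(C)=O | intermediate
6 | dioxolane, 6-(iodomethyl)-2,6-dimethyl-5-(2-methyl-1,3-dioxolan-2-yl)cyclohex-2-en-1-one (ring stereocentres as in 5) | IC[C@]1(C)[C@H](CC=C(C)C1=O)C2(C)OCCO2 | intermediate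
7 | dienyl triflate, 6-(iodomethyl)-2,6-dimethyl-5-(2-methyl-1,3-dioxolan-2-yl)cyclohexa-1,3-dien-1-yl trifluoromethanesulfonate | IC[C@]1(C)[C@H](C=CC(C)=C1OS(=O)(=O)C(F)(F)F)C2(C)OCCO2 | intermediate
8 | (3-ethoxy-3-oxopropyl)zinc bromide | CCOC(=O)CC[Zn]Br | starting material
9 | diene ester, ethyl 3-[6-(iodomethyl)-2,6-dimethyl-5-(2-methyl-1,3-dioxolan-2-yl)cyclohexa-1,3-dien-1-yl]propanoate | IC[C@]1(C)[C@H](C=CC(C)=C1CCC(=O)OCC)C2(C)OCCO2 | intermediate
10 | dienyl acid, the free acid of 9 | IC[C@]1(C)[C@H](C=CC(C)=C1CCC(=O)O)C2(C)OCCO2 | intermediate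
11 | dioxolane lactone, 10-(iodomethyl)-6,10-dimethyl-9-(2-methyl-1,3-dioxolan-2-yl)-1-oxaspiro[4.5]dec-6-en-2-one (lactone oxygen at C14 α, trans to the C8 methyl group) | IC[C@]1(C)[C@H](CC=C(C)[C@@]12CCC(=O)O2)C3(C)OCCO3 | intermediate
12 | spiro lactone ketone, 9-acetyl-10-(iodomethyl)-6,10-dimethyl-1-oxaspiro[4.5]dec-6-en-2-one (8β-methyl, 8α-CH2I, 9β-acetyl, 14α-O) | IC[C@]1(C)[C@H](CC=C(C)[C@@]12CCC(=O)O2)C(C)=O | intermediate
13 | 2-(trimethylsilyl)-1,3-dithiane | C[Si](C)(C)C1SCCCS1 | starting material
14 | ketene dithioacetal, 9-[1-(1,3-dithian-2-ylidene)ethyl]-10-(iodomethyl)-6,10-dimethyl-1-oxaspiro[4.5]dec-6-en-2-one | IC[C@]1(C)[C@H](CC=C(C)[C@@]12CCC(=O)O2)C(C)=C3SCCCS3 | intermediate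
15 | but-3-en-2-one (methyl vinyl ketone) | CC(=O)C=C | starting material
16 | B/C/D tricycle: trans-fused rings B and C, 5-acetyl (equatorial, 5α-H), 10-(1,3-dithian-2-yl), 8β- and 10β-methyl, 13-methyl, C12=C13, spiro γ-lactone at C14 | CC(=O)[C@@H]1CC[C@]2(C)[C@H](CC=C(C)[C@@]23CCC(=O)O3)[C@@]1(C)C4SCCCS4 | intermediate
17 | tertiary alcohol, 16 with 2-hydroxypropan-2-yl in place of acetyl at C5 | CC(C)(O)[C@@H]1CC[C@]2(C)[C@H](CC=C(C)[C@@]23CCC(=O)O3)[C@@]1(C)C4SCCCS4 | intermediate
18 | silyl ether, trimethylsilyl ether of 17 | C[Si](C)(C)OC(C)(C)[C@@H]1CC[C@]2(C)[C@H](CC=C(C)[C@@]23CCC(=O)O3)[C@@]1(C)C4SCCCS4 | intermediate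
19 | methyl 2-methyl-3-oxobutanoate | CC(=O)C(C)C(=O)OC | starting material
20 | methyl (E)-3-methoxy-2-methylbut-2-enoate | CO/C(C)=C(\C)C(=O)OC | intermediate
21 | (E)-3-methoxy-2-methylbut-2-enoic acid | CO/C(C)=C(\C)C(=O)O | intermediate
22 | (E)-3-methoxy-2-methylbut-2-enoyl chloride | CO/C(C)=C(\C)C(Cl)=O | intermediate
23 | β-keto lactone, 18 acylated at C16 with the (E)-3-methoxy-2-methylbut-2-enoyl group (C16 epimers and enol) | C[Si](C)(C)OC(C)(C)[C@@H]1CC[C@]2(C)[C@H](CC=C(C)[C@@]23CC(C(=O)/C(C)=C(\C)OC)C(=O)O3)[C@@]1(C)C4SCCCS4 | intermediate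
24 | hydroxy keto lactone, 23 with a 16-hydroxyl group syn to C13 | C[Si](C)(C)OC(C)(C)[C@@H]1CC[C@]2(C)[C@H](CC=C(C)[C@@]23C[C@@](O)(C(=O)/C(C)=C(\C)OC)C(=O)O3)[C@@]1(C)C4SCCCS4 | intermediate
25 | furanone alcohol: rings B–E complete, free tertiary alcohol at C4, 1,3-dithian-2-yl at C10 | CC(C)(O)[C@@H]1CC[C@]2(C)[C@H](CC=C(C)[C@@]23C[C@]5(OC(C)=C(C)C5=O)C(=O)O3)[C@@]1(C)C4SCCCS4 | intermediate
26 | bromoacetate of 25 | BrCC(=O)OC(C)(C)[C@@H]1CC[C@]2(C)[C@H](CC=C(C)[C@@]23C[C@]5(OC(C)=C(C)C5=O)C(=O)O3)[C@@]1(C)C4SCCCS4 | intermediate
27 | aldehyde, 26 with CHO (C1) in place of the dithiane at C10 | BrCC(=O)OC(C)(C)[C@@H]1CC[C@]2(C)[C@H](CC=C(C)[C@@]23C[C@]4(OC(C)=C(C)C4=O)C(=O)O3)[C@@]1(C)C=O | intermediate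
28 | hydroxy lactone, 1α-hydroxy (1S) deacetyl target | O[C@H]1CC(=O)OC(C)(C)[C@@H]2CC[C@]3(C)[C@H](CC=C(C)[C@@]34C[C@]5(OC(C)=C(C)C5=O)C(=O)O4)[C@@]12C | intermediate
29 | CNP0131208.2 | CC(=O)O[C@H]1CC(=O)OC(C)(C)[C@@H]2CC[C@]3(C)[C@H](CC=C(C)[C@@]34C[C@]3(OC(C)=C(C)C3=O)C(=O)O4)[C@@]12C | target

**Step count and risks**

Total step count: 20. Longest linear sequence: 17 (steps 1–11 and 15–20).

Steps most likely to fail:

1. Step 10 (proposed new method). The C7 radical may be lost by intramolecular 1,5-hydrogen transfer from the allylic C10 methyl group or by premature reduction, the C5 radical may oligomerise with 15, and the dithianyl radical at C1 may add to a second molecule of 15 before it is reduced. Fallback (two discrete, known radical steps): setting out from 14, Giese addition of the C7 radical (Bu3SnH, AIBN) to 3-(phenylthio)but-3-en-2-one would give the open-chain α-phenylthio ketone F1, the captodative adduct radical being reduced faster than it cyclises. In a second operation, slow addition of Bu3SnH and AIBN to F1 in dilute benzene, with no enone present, would regenerate the C5 α-keto radical by C–S homolysis and close ring B by 6-exo cyclisation, returning to the route at 16.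

2. Step 19. SmI2 may reduce the α-oxygenated furanone ketone in competition with the bromoacetate, the aldehyde may undergo pinacol coupling, or the aldol addition may show poor facial selectivity at C1. Fallback: setting out from 26, Arbuzov reaction with P(OEt)3 would give the phosphonoacetate F2, and PhI(OCOCF3)2 would unmask the phosphonate aldehyde F3. Intramolecular Horner–Wadsworth–Emmons olefination (LiCl, DBU) would give the α,β-unsaturated ε-lactone F4, and nucleophilic epoxidation (t-BuOOH, DBU) on the α-face, anti to the C10 methyl group, would give the 1α,2α-epoxy lactone F5. Reductive opening at C2 with (PhSe)2, NaBH4 and AcOH would return to the route at 28.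

3. Step 16. The hydroxylation at C16 relies on remote induction from the spiro centre and may show reversed facial selectivity, and the oxidant may also attack the dithiane sulfur. Fallback (the two C16 substituents are attached in the opposite order): setting out from 18, hydroxylation of the lactone enolate (LiN(SiMe3)2, then the oxaziridine) would give the α-hydroxy lactone F6, whose C16 configuration is irrelevant, and silylation (Me3SiCl, imidazole) would give the bis-silyl ether F7. C-acylation of the enolate of F7 with 22 would give the acylated silyloxy lactone F8, the acyl group now entering on the face that the oxidant preferred. PPTS in methanol would then remove both silyl groups and close ring E, returning to the route at 25.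

Further compounds
F1 | step 10 | open-chain α-phenylthio ketone (14 with CH2CH2CH(SPh)C(=O)CH3 in place of CH2I) | CC(=O)C(Sc1ccccc1)CC[C@]1(C)[C@H](CC=C(C)[C@@]12CCC(=O)O2)C(C)=C3SCCCS3
F2 | step 19 | phosphonoacetate (26 with P(O)(OEt)2 in place of Br) | CCOP(=O)(OCC)CC(=O)OC(C)(C)[C@@H]1CC[C@]2(C)[C@H](CC=C(C)[C@@]23C[C@]5(OC(C)=C(C)C5=O)C(=O)O3)[C@@]1(C)C4SCCCS4
F3 | step 19 | phosphonate aldehyde | CCOP(=O)(OCC)CC(=O)OC(C)(C)[C@@H]1CC[C@]2(C)[C@H](CC=C(C)[C@@]23C[C@]4(OC(C)=C(C)C4=O)C(=O)O3)[C@@]1(C)C=O
F4 | step 19 | α,β-unsaturated ε-lactone (C1=C2) | C1=CC(=O)OC(C)(C)[C@@H]2CC[C@]3(C)[C@H](CC=C(C)[C@@]34C[C@]5(OC(C)=C(C)C5=O)C(=O)O4)[C@@]12C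
F5 | step 19 | 1α,2α-epoxy lactone | O6[C@H]1[C@@H]6C(=O)OC(C)(C)[C@@H]2CC[C@]3(C)[C@H](CC=C(C)[C@@]34C[C@]5(OC(C)=C(C)C5=O)C(=O)O4)[C@@]12C
F6 | step 16 | α-hydroxy lactone (18 with OH at C16, epimers) | C[Si](C)(C)OC(C)(C)[C@@H]1CC[C@]2(C)[C@H](CC=C(C)[C@@]23CC(O)C(=O)O3)[C@@]1(C)C4SCCCS4
F7 | step 16 | bis-silyl ether (F6 with OSiMe3 at C16) | C[Si](C)(C)OC(C)(C)[C@@H]1CC[C@]2(C)[C@H](CC=C(C)[C@@]23CC(O[Si](C)(C)C)C(=O)O3)[C@@]1(C)C4SCCCS4
F8 | step 16 | acylated silyloxy lactone (F7 C-acylated at C16, acyl syn to C8) | C[Si](C)(C)OC(C)(C)[C@@H]1CC[C@]2(C)[C@H](CC=C(C)[C@@]23C[C@@](O[Si](C)(C)C)(C(=O)/C(C)=C(\C)OC)C(=O)O3)[C@@]1(C)C4SCCCS4
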